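The constants were chosen freely; what happens was integrated by code.

Your three flasks are neighbours: the charges, the gas and the run time match, and the temperature differs.

| flask | starting material | second substrate | gas | temperature | time |
|---|---|---|---|---|---|
| alder | 0.050 M | 0.0250 M | 6.1 mM (held) | −25 °C | 1.0 min |
| elm | 0.050 M | 0.0250 M | 6.1 mM (held) | 0 °C | 1.0 min |
| oak | 0.050 M | 0.0250 M | 6.1 mM (held) | 25 °C | 1.0 min |

* the flask with the highest amount of target, in percent of the starting material charged ("all alike" if they lie within 1.5 percentage points) (alder / elm / oak / all alike)
* final target, as a percentage of the starting material charged, in alder
* final target, as a percentage of the starting material charged, in elm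
* final target, as a percentage of the starting material charged, in oak

- at the start none of partner is dissolved
- the constants hold at 25 °C; other temperatures follow from the activation energies and enthalpies

    starting material + partner ⇌ target (K1 = 430 M⁻¹, k1 = 8.1 M⁻¹ s⁻¹, Ea1 = 38.0 kJ mol⁻¹, ΔH1 = −60.0 kJ mol⁻¹)
    second substrate + partner ⇌ second product (K2 = 740 M⁻¹, k2 = 0.41 M⁻¹ s⁻¹, Ea2 = 63.0 kJ mol⁻¹, ΔH2 = −22.0 kJ mol⁻¹)
    target → over-reaction product (k3 = 0.034 s⁻¹, Ea3 = 84.0 kJ mol⁻¹)
    gas ⇌ partner, rate k4*(csat - [partner]) (k4 = 1.4 s⁻¹, csat = 6.1 mM)
    (constants at 25 °C)

Before any run, count lifetimes. The partner dissolves with a lifetime of 0.714 s, far shorter than the run, so I set [partner] at 6.1 mM, which makes step 1 pseudo-first-order, and I leave the second substrate aside. Each count below is the run time divided by a lifetime. Making is the starting material turning into target at that [partner], undoing is target falling back to starting material and partner, and over-reaction is target lost to over-reaction product.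

- alder: making 0.135, undoing 3.92 × 10⁻⁴, over-reaction 0.00221, drain 0.00220
- elm: making 0.729, undoing 0.0303, over-reaction 0.0918, drain 0.0876
- oak: making 2.96, undoing 1.13, over-reaction 2.04, drain 1.23

The last column is the quantity to carry, the drain count: the number of lifetimes that the pool of starting material plus target lives through in the run. It is the smaller of two decay counts whose sum is the sum of the other three columns and whose product is making times over-reaction.

Read the rows downward. In alder, making stays below one lifetime, and over-reaction is far smaller than making, so the flask is still filling. In elm, making is larger than in alder, while the drain is far smaller than in oak. In oak, the drain passes one lifetime, so the pool itself is emptying.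

Target is making divided by the difference of the two decay counts, times the difference of their exponential decays. I commit to 12.6% in alder, 48.5% in elm and 22.9% in oak, which puts elm first.

The forecast, made by someone who saw the problem and no run, names elm and gives 12.4%, 47% and 23% in alder, elm and oak, saying that in the hottest flask “the reverse step and over-reaction consume it”. Its elm figure is lower than mine, and its first place agrees with mine.

The simulation gives 12.3%, 46.6% and 24.2%, and the forecast stands. Elm holds more target than the other two, with 51.0% of the starting material still unconverted.

At the asked time, oak makes target at 0.489 of the rate at which it is used up, each step taken net, so its target is falling. Now read oak later, at 2.5 min. The drain count grows with time to 3.09, and the same reckoning leaves 3.70% target. That later oak reading holds 4.10% target, beside 2.71% starting material and 93.2% over-reaction product.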